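## Retrosynthetic overview

1. The 3-O-vanilloyl group is carried from the start: vanillic acid 1 and chloroketone 2 give phenacyl ester 3 by carboxylate alkylation.
2. Ring C is the only ring formed: aldehyde 4 and 3 give chalcone 5, whose A-ring phenol closes the O1–C2 bond to give the anthocyanidin ester 6 (3-O-vanilloylcyanidin).
3. Both stereocentres are set last in one operation: an asymmetric, anthocyanidin-reductase-like double reduction of 6, through 7 and 8, gives the cis-(2R,3R) flavan 9.
4. Rings A, B and the vanilloyl ring are bought; no protecting groups are used.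

The target 9 is (−)-epicatechin 3-O-vanillate, with C2 = R and C3 = R (2,3-cis).

Assumption: the sense of induction in step 3 has no direct precedent. (R)-SegPhos is written; the (S) ligand is used instead if the first run gives the 2S,3S ester (checked by chiral HPLC and CD against (−)-epicatechin-type esters).

## Route

Step 1
Reactants: 1 vanillic acid; 2 2-chloro-1-(3,4-dihydroxyphenyl)ethan-1-one
Product: 3 2-(3,4-dihydroxyphenyl)-2-oxoethyl 4-hydroxy-3-methoxybenzoate
Conditions: NaHCO3 (1.0 equiv to 1), EtOH/H2O 3:1, N2, reflux, 8 h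
Reagents that add atoms: none
Why: SN2 alkylation of a carboxylate by an α-chloroketone (phenacyl ester formation); bicarbonate in aqueous ethanol ionises only the CO2H (pKa about 4.5) and not the phenols (pKa 7.5 or higher), and no stereocentre is involved.

Step 2
Reactants: 3 2-(3,4-dihydroxyphenyl)-2-oxoethyl 4-hydroxy-3-methoxybenzoate; 4 2,4,6-trihydroxybenzaldehyde
Product: 6 3-O-vanilloylcyanidin chloride, via chalcone 5 (not isolated)
Conditions: dry HCl(g), EtOAc/AcOH 4:1, 0 °C then rt, 48 h; Et2O, filtration
Reagents that add atoms: hydrogen chloride, Cl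
Why: Robinson anthocyanidin synthesis: acid-catalysed aldol condensation of the enol of 3 with 4 gives chalcone 5, whose ortho-phenol adds to the protonated ketone (O1–C2 closure, as when chalcones close to flavonoids in plants) and two molecules of water are lost to give the aromatic flavylium ion; the anhydrous, non-nucleophilic medium keeps the 3-O-aroyl ester intact and no stereocentre is formed.

Step 3
Reactants: 6 3-O-vanilloylcyanidin chloride
Product: 9 (−)-epicatechin 3-O-vanillate (2R,3R), via flav-2-ene 7 (not isolated), via oxocarbenium 8 (not isolated)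
Conditions: H2 (50 bar), [Ir(cod)Cl]2 (1 mol %), (R)-SegPhos (2.2 mol %), THF/HFIP 4:1, 30 °C, 24 h
Reagents that add atoms: none
Why: Proposed new method: the flavylium ion is the oxygen analogue of the quinolinium, isoquinolinium and pyridinium halides that Ir–bisphosphine hydrides reduce by stepwise outer-sphere H−/H+ transfer; hydride adds at C4 to give the achiral flav-2-ene 7, the HCl set free reversibly protonates its enol-ether carbon C3 to oxocarbenium 8 (its C3 epimers equilibrate through 7), and the chiral Ir–H reduces the 3R ion at C2 on the face anti to the pseudo-axial acyloxy group (dynamic kinetic resolution), so the aryl and acyloxy groups end up cis and both centres are set as 2R,3R in one operation; the closest known reactions are the Ir-catalysed asymmetric hydrogenation of 2,3-disubstituted quinolines (cis products by the same 1,4-reduction, protonation, 1,2-reduction sequence), the catalytic hydrogenation of cyanidin chloride to racemic epicatechin, and the NADPH-dependent anthocyanidin reductase in plants.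

## Compound list

1 | vanillic acid (4-hydroxy-3-methoxybenzoic acid) | COc1cc(C(=O)O)ccc1O | starting material
2 | 2-chloro-1-(3,4-dihydroxyphenyl)ethan-1-one | O=C(CCl)c1ccc(O)c(O)c1 | starting material
3 | 2-(3,4-dihydroxyphenyl)-2-oxoethyl 4-hydroxy-3-methoxybenzoate | COc1cc(C(=O)OCC(=O)c2ccc(O)c(O)c2)ccc1O | intermediate
4 | 2,4,6-trihydroxybenzaldehyde | O=Cc1c(O)cc(O)cc1O | starting material
5 | 3-(3,4-dihydroxyphenyl)-3-oxo-1-(2,4,6-trihydroxyphenyl)prop-1-en-2-yl 4-hydroxy-3-methoxybenzoate; not isolated; E/Z isomers interconvert in HCl, drawn as the E isomer (A-ring aryl cis to the ketone) that cyclises | COc1cc(C(=O)O/C(=C/c2c(O)cc(O)cc2O)C(=O)c2ccc(O)c(O)c2)ccc1O | intermediate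
6 | 2-(3,4-dihydroxyphenyl)-5,7-dihydroxy-3-[(4-hydroxy-3-methoxybenzoyl)oxy]chromenylium chloride (3-O-vanilloylcyanidin chloride) | COc1cc(C(=O)Oc2cc3c(O)cc(O)cc3[o+]c2-c2ccc(O)c(O)c2)ccc1O.[Cl-] | intermediate
7 | 2-(3,4-dihydroxyphenyl)-5,7-dihydroxy-4H-chromen-3-yl 4-hydroxy-3-methoxybenzoate (flav-2-ene); not isolated; achiral | COc1cc(C(=O)OC2=C(c3ccc(O)c(O)c3)Oc3cc(O)cc(O)c3C2)ccc1O | intermediate
8 | (3R)-2-(3,4-dihydroxyphenyl)-5,7-dihydroxy-3-[(4-hydroxy-3-methoxybenzoyl)oxy]-3,4-dihydrochromenylium chloride; not isolated; in fast equilibrium with its 3S enantiomer through 7, drawn as the 3R ion that is reduced | COc1cc(C(=O)O[C@@H]2Cc3c(O)cc(O)cc3[O+]=C2c2ccc(O)c(O)c2)ccc1O.[Cl-] | intermediate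
9 | (2R,3R)-2-(3,4-dihydroxyphenyl)-5,7-dihydroxy-3,4-dihydro-2H-chromen-3-yl 4-hydroxy-3-methoxybenzoate ((−)-epicatechin 3-O-vanillate, 2,3-cis) | COc1cc(C(=O)O[C@@H]2Cc3c(O)cc(O)cc3O[C@@H]2c2ccc(O)c(O)c2)ccc1O | target

## Step count and risk

Total steps: 3. Longest linear sequence: 3 (1 + 2 → 3 → 6 → 9).

Steps most likely to fail, in order of risk: step 3, step 2, step 1.

Step 3 is the main risk. The regiochemistry of the first hydride transfer (C4 rather than C2), catalyst inhibition by the free catechol, and the level of enantio- and diastereocontrol are all untested. The fallback gives up asymmetric catalysis for resolution. It sets out from 6: heterogeneous hydrogenation (H2 1–3 atm, PtO2, AcOH/EtOAc, rt) adds hydrogen syn across the flav-2-ene and gives the racemic cis ester F1. Preparative chiral SFC on an immobilised amylose phase (CO2/MeOH, 0.1 % HCO2H) then separates the enantiomers, and the route is rejoined at 9.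

Step 2 may fail because aldehyde 4 is a weak, hydrogen-bonded electrophile that tends to self-condense to xanthylium dyes. The fallback replaces the direct aldol by iminium (Mannich-type) activation. It sets out from 4: aniline in EtOH at rt gives the crystalline anil 2-[(E)-(phenylimino)methyl]benzene-1,3,5-triol F2. F2 and 3 in dry HCl/EtOAc–AcOH react through the protonated imine to the β-anilino ketone F3, which is not isolated. F3 loses aniline to give chalcone 5, which closes in the same flask, and the route is rejoined at 6.

Step 1 may fail through competing O-alkylation by the acidic catechol of 2 (self-condensation). The fallback masks that catechol under acidic conditions. It sets out from 2: Ac2O with catalytic H2SO4 (0 °C to rt) gives 4-(2-chloroacetyl)-1,2-phenylene diacetate F4. F4 with 1 and KHCO3 in DMF at 40 °C gives the diacetate phenacyl ester F5. Catalytic HCl in MeOH (0 °C to rt) then removes the two aryl acetates by methanolysis, leaving the slower-reacting benzoate ester untouched, and the route is rejoined at 3.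

## Further compounds

F1 | step 3 | racemic cis-2-(3,4-dihydroxyphenyl)-5,7-dihydroxy-3,4-dihydro-2H-chromen-3-yl 4-hydroxy-3-methoxybenzoate (1:1 mixture of 2R,3R and 2S,3S) | COc1cc(C(=O)O[C@@H]2Cc3c(O)cc(O)cc3O[C@@H]2c2ccc(O)c(O)c2)ccc1O.COc1cc(C(=O)O[C@H]2Cc3c(O)cc(O)cc3O[C@H]2c2ccc(O)c(O)c2)ccc1O
F2 | step 2 | 2-[(E)-(phenylimino)methyl]benzene-1,3,5-triol | Oc1cc(O)c(/C=N/c2ccccc2)c(O)c1
F3 | step 2 | 1-anilino-3-(3,4-dihydroxyphenyl)-3-oxo-1-(2,4,6-trihydroxyphenyl)propan-2-yl 4-hydroxy-3-methoxybenzoate (racemic diastereomer mixture, not isolated) | COc1cc(C(=O)OC(C(Nc2ccccc2)c2c(O)cc(O)cc2O)C(=O)c2ccc(O)c(O)c2)ccc1O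
F4 | step 1 | 4-(2-chloroacetyl)-1,2-phenylene diacetate | CC(=O)Oc1ccc(C(=O)CCl)cc1OC(C)=O
F5 | step 1 | 2-(3,4-diacetoxyphenyl)-2-oxoethyl 4-hydroxy-3-methoxybenzoate | COc1cc(C(=O)OCC(=O)c2ccc(OC(C)=O)c(OC(C)=O)c2)ccc1O
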